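**Assumption:** the target has no stereocenters, so there is no enantiomer to set. It is written as the diketo tautomer, although it exists largely as the enol.

## Retrosynthetic overview
- The aryl ring already exists in the starting material, so no rings are formed.
- Target → β-oxygenation of an ynone. The 1,3-diketone is unmasked by regioselective, carbonyl-directed hydration of the C4≡C5 alkyne of a 1-aryl-hexadec-4-yn-3-one.
- The ynone is made by acyl-Sonogashira coupling of an aryl-propanoyl chloride with 1-tridecyne. This avoids the usual Claisen or aldol/oxidation routes.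
- The phenol is carried as its acetate, which survives the coupling and hydration and is removed last.
- The acid chloride comes from dihydroferulic acid (phenol acetylation, then oxalyl chloride).

## Route

**Step 1**
Reactants: 1 (dihydroferulic acid, 3-(4-hydroxy-3-methoxyphenyl)propanoic acid); 2 (acetic anhydride)
Product: 3 (3-(4-acetoxy-3-methoxyphenyl)propanoic acid)
Conditions: 2 (1.2 equiv), 1 M NaOH aq, 0 °C, 30 min; then acidify with 1 M HCl.
Reagents that add atoms: acetic anhydride, CC(=O)OC(C)=O
Why: Schotten–Baumann O-acetylation acts on the phenolate, and any mixed anhydride formed at the carboxylate hydrolyzes in water.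

**Step 2**
Reactants: 3; 4 (oxalyl chloride)
Product: 5 (3-(4-acetoxy-3-methoxyphenyl)propanoyl chloride)
Conditions: 4 (1.3 equiv), cat. DMF, CH2Cl2, 0 °C → rt, 2 h; evaporate.
Reagents that add atoms: oxalyl chloride, ClC(=O)C(=O)Cl
Why: Vilsmeier-type catalytic acid chloride formation, with CO, CO2 and HCl as the only byproducts, so the aryl acetate is untouched.

**Step 3**
Reactants: 5; 6 (1-tridecyne)
Product: 7 (2-methoxy-4-(3-oxohexadec-4-yn-1-yl)phenyl acetate)
Conditions: 6 (1.1 equiv), PdCl2(PPh3)2 (2 mol%), CuI (2 mol%), Et3N (1.5 equiv), THF, 0 °C → rt, 4 h.
Reagents that add atoms: 1-tridecyne, C#CCCCCCCCCCCC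
Why: acyl Sonogashira coupling (Pd/Cu) of a terminal alkyne with an acid chloride gives the ynone directly, and it places the alkyne at C4–C5, exactly where the two carbonyls are needed.

**Step 4**
Reactants: 7; 8 (water)
Product: 9 (2-methoxy-4-(3,5-dioxohexadecyl)phenyl acetate)
Conditions: Ph3PAuCl (3 mol%), AgOTf (3 mol%), MeOH/H2O 9:1, 50 °C, 6 h; then add a few drops of 1 M HCl and stir 1 h to hydrolyze any β-methoxyenone.
Reagents that add atoms: water, O
Why: carbonyl-polarized alkyne hydration puts the nucleophile (H2O, or MeOH followed by hydrolysis of the β-methoxyenone) on the β-carbon C5, and tautomerization gives the 1,3-diketone. Known chemistry, but substrate-dependent.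

**Step 5**
Reactants: 9
Product: 10 ([12]-gingerdione, 1-(4-hydroxy-3-methoxyphenyl)hexadecane-3,5-dione)
Conditions: K2CO3 (1.2 equiv), MeOH, 0 °C, 30 min; quench with sat. NH4Cl.
Reagents that add atoms: none (the acetyl group is lost as methyl acetate)
Why: transesterification cleaves the aryl acetate selectively. The diketone is partly deprotonated under these conditions, which protects it from retro-Claisen cleavage. No stereocenter is involved.

## Self-check
- Target: ArCH2CH2–CO–CH2–CO–C11H23 with Ar = 4-hydroxy-3-methoxyphenyl, a C16 chain with carbonyls at C3 and C5. Compound 7 has C3 carbonyl, C4≡C5 and C6–C16 (11 carbons, from 1-tridecyne, which has 13 carbons in total).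
- Atom balance: 7 + H2O → 9, and 9 − Ac + H → 10.
- Functional groups: the aryl acetate survives Steps 2–4, the methyl ether is inert throughout, and the enolizable acid chloride is used at low temperature.
- There are no stereocenters, so none can be scrambled.

## Compound list
1 | dihydroferulic acid | OC(=O)CCc1ccc(O)c(OC)c1 | starting material
2 | acetic anhydride | CC(=O)OC(C)=O | reagent/starting material
3 | 3-(4-acetoxy-3-methoxyphenyl)propanoic acid | CC(=O)Oc1ccc(CCC(=O)O)cc1OC | intermediate
4 | oxalyl chloride | ClC(=O)C(=O)Cl | reagent/starting material
5 | 3-(4-acetoxy-3-methoxyphenyl)propanoyl chloride | CC(=O)Oc1ccc(CCC(=O)Cl)cc1OC | intermediate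
6 | 1-tridecyne | C#CCCCCCCCCCCC | starting material
7 | 2-methoxy-4-(3-oxohexadec-4-yn-1-yl)phenyl acetate | CC(=O)Oc1ccc(CCC(=O)C#CCCCCCCCCCCC)cc1OC | intermediate
8 | water | O | reagent
9 | 2-methoxy-4-(3,5-dioxohexadecyl)phenyl acetate | CC(=O)Oc1ccc(CCC(=O)CC(=O)CCCCCCCCCCC)cc1OC | intermediate
10 | [12]-gingerdione | CCCCCCCCCCCC(=O)CC(=O)CCc1ccc(O)c(OC)c1 | target

## Totals
Total step count: 5. Longest linear sequence: 5 steps from 1.

## Three steps most likely to fail
1. **Step 4 (ynone hydration).** Gold may stall at the β-methoxyenone, or the electron-rich arene may attack the alkyne (hydroarylation). Fallback: add morpholine or pyrrolidine to give the β-enaminone, then hydrolyze it with aqueous HCl/THF.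
2. **Step 3 (acyl Sonogashira).** Ketene formation from the enolizable acid chloride, or Glaser homocoupling of the alkyne, could lower the yield. Fallback: swap the coupling for addition of lithium tridecynide to the TBS-protected Weinreb amide of the acid, in place of the acetate/acid-chloride coupling.
3. **Step 5 (deacetylation).** Retro-Claisen cleavage or aldol-type decomposition of the diketone under base is possible. Fallback: carry a benzyl ether instead of the acetate (benzylate 1, saponify, then follow Steps 2–4) and remove it at the end by H2, Pd/C under neutral conditions.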